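The data come from a simulation with made-up constants; scatter was added.

Wednesday's run, at a lower loading of 2.3 mol% against 3.2 mol% in Friday's, has more of its charge in chains at 5.00 h than Friday's, 34.7% against 27.2%.

| flask | free monomer | initiator | remark | time |
|---|---|---|---|---|
| Friday's | 0.80 M | 3.2 mol% | run made earlier |  |
| Saturday's | 0.80 M | 5.1 mol% | run made earlier |  |
| Wednesday's | 1.6 M | 2.3 mol% | run made earlier |  |
| flask | 0.80 M | 2.3 mol% |  | 8.0 h |

| run | time / h | monomer in chains / % |
|---|---|---|
| Friday's | 0.417 | 1.2 |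
| Friday's | 0.667 | 3.8 |
| Friday's | 0.833 | 1.8 |
| Friday's | 1.33 | 7.8 |
| Friday's | 2.00 | 11.6 |
| Friday's | 3.00 | 19.6 |
| Friday's | 5.00 | 27.2 |
| Saturday's | 0.417 | 3.8 |
| Saturday's | 0.667 | 4.7 |
| Saturday's | 0.833 | 6.4 |
| Saturday's | 1.33 | 11.4 |
| Saturday's | 2.00 | 18.4 |
| Saturday's | 3.00 | 26.3 |
| Saturday's | 5.00 | 41.6 |
| Wednesday's | 1.00 | 9.1 |
| Wednesday's | 2.00 | 16.8 |
| Wednesday's | 3.00 | 26.1 |
| Wednesday's | 4.00 | 29.9 |
| Wednesday's | 5.00 | 34.7 |

(readings scatter by 1 percentage point)



1. amount of monomer in chains in percent of the free monomer charged, at 50 min, 3.0 h and 8.0 h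

So loading does not order these runs, but the initiator concentration c_I, the free monomer charge times the loading, may: it is 0.0256 M in Friday's run and 0.0368 M in Wednesday's. Read as a pseudo-first-order course, each run gives k_app, minus the logarithm of the fraction not in chains, divided by time: 0.0635 h⁻¹ for Friday's and 0.0852 h⁻¹ for Wednesday's at their last readings. Divided by c_I, these readings become 2.48 L mol⁻¹ h⁻¹ and 2.32 L mol⁻¹ h⁻¹, so κ, k_app per unit of c_I, is taken as their mean, 2.40 L mol⁻¹ h⁻¹, and Saturday's run stays aside as a test.

The flask has c_I of 0.01840 M, so its k_app is 0.0441 h⁻¹. The reckoning made here, with no lag, gives 3.61%, 12.4% and 29.7%. The forecast, holding “the rate depends on initiator concentration, not mol%”, gives 3.2%, 12.5% and 29%, and its first value is lower than this reckoning's.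

The flask gives 3.07%, 13.6% and 29.8%.

    free monomer + initiator → living end + monomer in chains (k = 1.10 L mol⁻¹ h⁻¹)
    2 free monomer → self-condensation product (k = 0.120 L mol⁻¹ h⁻¹)
    free monomer + living end → monomer in chains + living end, rate k3*[living end]*[free monomer] (k = 5.10 L mol⁻¹ h⁻¹)

Read back from the flask's value at 8.0 h, κ is 2.40 L mol⁻¹ h⁻¹; on Saturday's run, 2.40 L mol⁻¹ h⁻¹ gives 38.7% at 5.00 h, less than the reading of 41.6%. At 3.50 h, the flask's free monomer goes into chains at 0.88 of the rate at which it goes into self-condensation product. At 8.00 h, the flask holds 29.8% monomer in chains and, with each of its molecules counted as two, 45.9% self-condensation product.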